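**Plan**

1. Retrosynthetic cuts, in order: (i) the C2=C3 bond of the indenone five-membered ring (intramolecular aldol condensation); (ii) C3–CH3, with C3 traced back to the carbonyl carbon of a phthalide whose ring oxygen sits on the future isobutyryl carbon at C4; (iii) C1–C2, by homologation of an aryl aldehyde with an azulenyl diazoalkane; (iv) the aryl C4–carbinol bond (arylmagnesium plus isobutyraldehyde).
2. Enabling feature: in the five-membered ring, C1(=O)–C2=C3(CH3) is a β-methyl enone (aldol retron). C2 lies between the C1 carbonyl and the electron-rich azulene carbon, so it is the most acidic CH2 of the open form. C3 and the C4 acyl carbon are ortho on the benzene ring, so one lactone ring masks both.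
3. Forward order: the benzene ring is bought; temporary phthalide ring (step 1); formyl group (step 2); guaiazulene joined as its tosylhydrazone (steps 3–5); silyl enol ether helper (step 6); lactone opening by MeLi and closure of the five-membered ring (step 7); oxidation of the carbinol to the isobutyryl ketone (step 8).
4. Stereochemistry: the target has no stereocenter. The carbinol center from step 1 is carried racemic and erased in step 8; the hemiketal and aldol centers and the enol ether geometry are transient.

Key step: step 7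

Remark: Az denotes the 3,8-dimethyl-5-(propan-2-yl)azulen-1-yl group (guaiazulene bonded through its free five-membered-ring carbon); compounds 1, 2 and 8, LiTMP and i-PrMgCl·LiCl are taken as commercial.

**Route**

Step 1
Reactants: 1 methyl 2-bromo-3-methylbenzoate; 2 2-methylpropanal (isobutyraldehyde)
Product: 5 7-bromo-6-methyl-3-(propan-2-yl)-2-benzofuran-1(3H)-one (racemic), via arylmagnesium chloride 3 (not isolated), via magnesium alkoxide 4 (not isolated)
Conditions: LiTMP (lithium 2,2,6,6-tetramethylpiperidide), MgCl2, THF, −78 °C; then 2, −78 → 25 °C; aq. HCl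
Reagents that add atoms: isobutyraldehyde (compound 2), CC(C)C=O
Why: Ester-directed ortho-metalation with in situ magnesium trapping (the only ring hydrogen ortho to the ester is the one wanted; Br and CH3 block the other side), 1,2-addition of the arylmagnesium to the aldehyde and lactonization of the alkoxide onto the ortho ester should give the phthalide, whose carbinol center forms racemic and is erased in step 8.

Step 2
Reactants: 5 7-bromo-6-methyl-3-(propan-2-yl)-2-benzofuran-1(3H)-one
Product: 7 5-methyl-3-oxo-1-(propan-2-yl)-1,3-dihydro-2-benzofuran-4-carbaldehyde (racemic), via lactone arylmagnesium chloride 6 (not isolated)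
Conditions: i-PrMgCl·LiCl, THF, −20 °C; DMF, −20 → 0 °C; aq. HCl
Reagents that add atoms: N,N-dimethylformamide, CN(C)C=O
Why: Bromine–magnesium exchange with the turbo-Grignard reagent is accelerated by the ortho lactone carbonyl and tolerates the lactone at low temperature, and Bouveault formylation of the arylmagnesium with DMF should deliver the aldehyde.

Step 3
Reactants: 8 guaiazulene (1,4-dimethyl-7-(propan-2-yl)azulene)
Product: 10 3,8-dimethyl-5-(propan-2-yl)azulene-1-carbaldehyde, via iminium chloride 9 (not isolated)
Conditions: POCl3, DMF, 0 → 25 °C; aq. NaOH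
Reagents that add atoms: N,N-dimethylformamide, CN(C)C=O; water, O
Why: Vilsmeier–Haack formylation should occur at the only free, strongly nucleophilic position of the five-membered ring of guaiazulene.

Step 4
Reactants: 10 3,8-dimethyl-5-(propan-2-yl)azulene-1-carbaldehyde
Product: 11 (E)-N'-(Az-methylidene)-4-methylbenzenesulfonohydrazide
Conditions: TsNHNH2, MeOH, 25 °C
Reagents that add atoms: 4-methylbenzenesulfonohydrazide, Cc1ccc(S(=O)(=O)NN)cc1
Why: Condensation of the aldehyde with the sulfonyl hydrazide (hydrazone formation) should give the E tosylhydrazone.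

Step 5
Reactants: 11 (E)-N'-(Az-methylidene)-4-methylbenzenesulfonohydrazide; 7 5-methyl-3-oxo-1-(propan-2-yl)-1,3-dihydro-2-benzofuran-4-carbaldehyde
Product: 14 7-(2-Az-acetyl)-6-methyl-3-(propan-2-yl)-2-benzofuran-1(3H)-one (racemic), via hydrazone sodium salt 12 (not isolated), via diazoalkane 13 (not isolated)
Conditions: NaH, THF, 0 °C; then 7, 1,4-dioxane, 90 °C
Reagents that add atoms: none
Why: Bamford–Stevens generation of the azulenyl diazoalkane from the preformed sodium salt (no excess base), its addition to the aldehyde carbonyl and loss of N2 with 1,2-hydride shift (formal insertion into the formyl C–H bond, the azulene-stabilized positive charge at the former diazo carbon favoring hydride migration) should give the aryl azulenylmethyl ketone.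

Step 6
Reactants: 14 7-(2-Az-acetyl)-6-methyl-3-(propan-2-yl)-2-benzofuran-1(3H)-one
Product: 15 trimethylsilyl enol ether of 14, 7-[(Z)-2-Az-1-(trimethylsilyloxy)ethenyl]-6-methyl-3-(propan-2-yl)-2-benzofuran-1(3H)-one (racemic; Z expected, geometry of no consequence)
Conditions: TMSOTf, Et3N, CH2Cl2, 0 °C
Reagents that add atoms: trimethylsilyl trifluoromethanesulfonate, C[Si](C)(C)OS(=O)(=O)C(F)(F)F
Why: Soft enolization (silyl triflate and amine) converts the only enolizable carbonyl into its silyl enol ether, which shields the C1 ketone from MeLi and prevents Claisen-type attack of a free enolate on the lactone.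

Step 7
Reactants: 15 7-[(Z)-2-Az-1-(trimethylsilyloxy)ethenyl]-6-methyl-3-(propan-2-yl)-2-benzofuran-1(3H)-one
Product: 19 2-Az-4-(1-hydroxy-2-methylpropyl)-3,7-dimethyl-1H-inden-1-one (racemic), via lithium hemiketalate 16 (not isolated), via hydroxy diketone 17 (not isolated), via aldol 18 (not isolated)
Conditions: MeLi, THF, −78 °C; then KOH, MeOH, −78 → 50 °C
Reagents that add atoms: methyllithium, [Li]C
Why: MeLi adds once to the lactone carbonyl (the future C3) at −78 °C, where the lithium hemiketalate 16 is stable and the silyl enol ether shields the C1 ketone; KOH/MeOH then removes the silyl group and opens the lactol to the 1,4-diketone 17. The C2 methylene of 17 (α to the C1 ketone and bonded to the azulene) is the most acidic site, so its enolate attacks the new acetyl carbonyl and forms the C2–C3 bond, and E1cB loss of water from aldol 18 gives the indenone. The closest known reaction types are organolithium addition to phthalides (lactol formation) and the base-mediated aldol cyclodehydration of 1-(2-acylphenyl)-2-arylethanones to 2-aryl-3-alkylindenones, the same closure that ends the benzylidenephthalide–Grignard indenone synthesis. The five-membered ring closes in the 5-(enolendo)-exo-trig mode common to all 1,4-diketone-to-cyclopentenone aldol cyclizations. No stereocenter is set: the hemiketal and aldol centers vanish and the remote carbinol stays racemic. The step needs chemoselectivity (lactone before ketone and a single addition, secured by the silyl enol ether and the low-temperature-stable hemiketalate) and site selectivity (C2 enolate onto C3 and not the acetyl enolate onto C1, secured by the far higher acidity of the doubly activated CH2 and by dehydration to the azulene-conjugated enone, which drains the reversible aldol equilibria).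

Step 8
Reactants: 19 2-Az-4-(1-hydroxy-2-methylpropyl)-3,7-dimethyl-1H-inden-1-one
Product: 20 2-Az-3,7-dimethyl-4-(2-methylpropanoyl)-1H-inden-1-one (CNP0225119.0)
Conditions: Dess–Martin periodinane, CH2Cl2, 0 → 25 °C
Reagents that add atoms: none
Why: Dess–Martin oxidation of the secondary benzylic alcohol to the isopropyl ketone proceeds under near-neutral conditions that should leave the trisubstituted azulene and the indenone untouched, and it removes the last stereocenter.

**Compound list**

1 | methyl 2-bromo-3-methylbenzoate | COC(=O)c1cccc(C)c1Br | starting material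
2 | 2-methylpropanal (isobutyraldehyde) | CC(C)C=O | starting material
3 | [3-bromo-2-(methoxycarbonyl)-4-methylphenyl]magnesium chloride (not isolated) | COC(=O)c1c([Mg]Cl)ccc(C)c1Br | intermediate
4 | chloromagnesium alkoxide of methyl 2-bromo-6-(1-hydroxy-2-methylpropyl)-3-methylbenzoate (racemic, not isolated) | COC(=O)c1c(C(O[Mg]Cl)C(C)C)ccc(C)c1Br | intermediate
5 | 7-bromo-6-methyl-3-(propan-2-yl)-2-benzofuran-1(3H)-one (racemic) | CC(C)C1OC(=O)c2c(Br)c(C)ccc12 | intermediate
6 | [5-methyl-3-oxo-1-(propan-2-yl)-1,3-dihydro-2-benzofuran-4-yl]magnesium chloride (racemic, not isolated) | CC(C)C1OC(=O)c2c([Mg]Cl)c(C)ccc12 | intermediate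
7 | 5-methyl-3-oxo-1-(propan-2-yl)-1,3-dihydro-2-benzofuran-4-carbaldehyde (racemic) | CC(C)C1OC(=O)c2c(C=O)c(C)ccc12 | intermediate
8 | guaiazulene, 1,4-dimethyl-7-(propan-2-yl)azulene | c1cc(C)c2cc(C(C)C)ccc(C)c1-2 | starting material
9 | N-(Az-methylidene)-N-methylmethanaminium chloride (not isolated) | C[N+](C)=Cc1cc(C)c2cc(C(C)C)ccc(C)c1-2.[Cl-] | intermediate
10 | 3,8-dimethyl-5-(propan-2-yl)azulene-1-carbaldehyde | O=Cc1cc(C)c2cc(C(C)C)ccc(C)c1-2 | intermediate
11 | (E)-N'-(Az-methylidene)-4-methylbenzenesulfonohydrazide | Cc1ccc(S(=O)(=O)N/N=C/c2cc(C)c3cc(C(C)C)ccc(C)c2-3)cc1 | intermediate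
12 | sodium salt of tosylhydrazone 11 (not isolated) | Cc1ccc(S(=O)(=O)[N-]/N=C/c2cc(C)c3cc(C(C)C)ccc(C)c2-3)cc1.[Na+] | intermediate
13 | 1-(diazomethyl)-3,8-dimethyl-5-(propan-2-yl)azulene (not isolated) | [N-]=[N+]=Cc1cc(C)c2cc(C(C)C)ccc(C)c1-2 | intermediate
14 | 7-(2-Az-acetyl)-6-methyl-3-(propan-2-yl)-2-benzofuran-1(3H)-one (racemic) | CC(C)C1OC(=O)c2c(C(=O)Cc3cc(C)c4cc(C(C)C)ccc(C)c3-4)c(C)ccc12 | intermediate
15 | 7-[(Z)-2-Az-1-(trimethylsilyloxy)ethenyl]-6-methyl-3-(propan-2-yl)-2-benzofuran-1(3H)-one (racemic) | CC(C)C1OC(=O)c2c(/C(O[Si](C)(C)C)=C/c3cc(C)c4cc(C(C)C)ccc(C)c3-4)c(C)ccc12 | intermediate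
16 | lithium hemiketalate from addition of CH3 to the lactone carbonyl of 15 (mixture of diastereomers, not isolated) | CC(C)C1OC(C)([O-])c2c(/C(O[Si](C)(C)C)=C/c3cc(C)c4cc(C(C)C)ccc(C)c3-4)c(C)ccc12.[Li+] | intermediate
17 | 1-[2-acetyl-3-(1-hydroxy-2-methylpropyl)-6-methylphenyl]-2-Az-ethan-1-one (racemic, open form of the lactol, not isolated) | CC(C)C(O)c1ccc(C)c(C(=O)Cc2cc(C)c3cc(C(C)C)ccc(C)c2-3)c1C(C)=O | intermediate
18 | 2-Az-3-hydroxy-4-(1-hydroxy-2-methylpropyl)-3,7-dimethyl-2,3-dihydro-1H-inden-1-one (mixture of diastereomers, not isolated) | CC(C)C(O)c1ccc(C)c2c1C(C)(O)C(c1cc(C)c3cc(C(C)C)ccc(C)c1-3)C2=O | intermediate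
19 | 2-Az-4-(1-hydroxy-2-methylpropyl)-3,7-dimethyl-1H-inden-1-one (racemic) | CC1=C(c2cc(C)c3cc(C(C)C)ccc(C)c2-3)C(=O)c2c(C)ccc(C(O)C(C)C)c21 | intermediate
20 | 2-[3,8-dimethyl-5-(propan-2-yl)azulen-1-yl]-3,7-dimethyl-4-(2-methylpropanoyl)-1H-inden-1-one | CC1=C(c2cc(C)c3cc(C(C)C)ccc(C)c2-3)C(=O)c2c(C)ccc(C(=O)C(C)C)c21 | target

**Step count and risks**

Total step count: 8. Longest linear sequence: 6 (steps 1, 2, 5, 6, 7, 8, or equally steps 3, 4, 5, 6, 7, 8).

Steps most likely to fail:

Step 7. MeLi may add a second time to the unmasked acetyl group, attack the seven-membered ring of the azulene, or remove the silyl group early so that the free enolate closes onto the lactone in a Claisen fashion. The fallback sets out from 15 and replaces the nucleophilic methyl transfer by a titanium methylenation. Petasis methylenation (Cp2TiMe2, toluene, 70 °C) should convert the lactone carbonyl into the exocyclic enol ether trimethyl{[(Z)-2-Az-1-[5-methyl-3-methylidene-1-(propan-2-yl)-1,3-dihydro-2-benzofuran-4-yl]ethenyl]oxy}silane F1. Aqueous oxalic acid in THF should hydrate the enol ether and cleave the silyl enol ether to give 17 (as its lactol), and KOH in MeOH then effects the same aldol cyclodehydration. The route is rejoined at 19.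

Step 5. The electron-rich diazoalkane may decompose (azine or carbene-dimer formation) faster than it adds to the doubly ortho-substituted aldehyde, or the aryl group may migrate instead of hydride. The fallback sets out from 5 and 8 and uses the native nucleophilicity of guaiazulene. Stille coupling of 5 with tributyl(1-ethoxyvinyl)stannane (PdCl2(PPh3)2, toluene, 100 °C) should give 7-(1-ethoxyethenyl)-6-methyl-3-(propan-2-yl)-2-benzofuran-1(3H)-one F2. Aqueous HCl should give the methyl ketone 7-acetyl-6-methyl-3-(propan-2-yl)-2-benzofuran-1(3H)-one F3. Riley oxidation (SeO2, dioxane/water, 90 °C) should give the arylglyoxal 2-[5-methyl-3-oxo-1-(propan-2-yl)-1,3-dihydro-2-benzofuran-4-yl]-2-oxoacetaldehyde F4. Guaiazulene 8 should add through its free five-membered-ring carbon to the aldehyde carbon (CH2Cl2, 25 °C) to give 7-(2-Az-2-hydroxyacetyl)-6-methyl-3-(propan-2-yl)-2-benzofuran-1(3H)-one F5. Ionic hydrogenation (Et3SiH, CF3CO2H, CH2Cl2, 0 °C) through the azulene-stabilized cation should remove the hydroxyl group. The route is rejoined at 14.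

Step 1. Metalation may occur at another site (the benzylic methyl group), or the hindered amide base may be too slow so that the ester is attacked. The fallback sets out from 1 and replaces deprotonation by catalytic C–H borylation. Ester-directed ortho borylation ([Ir(OMe)(cod)]2, P[3,5-(CF3)2C6H3]3, B2pin2, octane, 80 °C) should give methyl 2-bromo-3-methyl-6-(4,4,5,5-tetramethyl-1,3,2-dioxaborolan-2-yl)benzoate F6. Rhodium-catalyzed 1,2-addition of F6 to isobutyraldehyde 2 ([Rh(OH)(cod)]2, dioxane/water, 60 °C) with lactonization in the same flask should give the phthalide. The route is rejoined at 5.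

**Further compounds**

F1 | step 7 | trimethyl{[(Z)-2-Az-1-[5-methyl-3-methylidene-1-(propan-2-yl)-1,3-dihydro-2-benzofuran-4-yl]ethenyl]oxy}silane (racemic) | C=C1OC(C(C)C)c2ccc(C)c(/C(O[Si](C)(C)C)=C/c3cc(C)c4cc(C(C)C)ccc(C)c3-4)c12
F2 | step 5 | 7-(1-ethoxyethenyl)-6-methyl-3-(propan-2-yl)-2-benzofuran-1(3H)-one (racemic) | CCOC(=C)c1c(C)ccc2c1C(=O)OC2C(C)C
F3 | step 5 | 7-acetyl-6-methyl-3-(propan-2-yl)-2-benzofuran-1(3H)-one (racemic) | CC(=O)c1c(C)ccc2c1C(=O)OC2C(C)C
F4 | step 5 | 2-[5-methyl-3-oxo-1-(propan-2-yl)-1,3-dihydro-2-benzofuran-4-yl]-2-oxoacetaldehyde (racemic) | O=CC(=O)c1c(C)ccc2c1C(=O)OC2C(C)C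
F5 | step 5 | 7-(2-Az-2-hydroxyacetyl)-6-methyl-3-(propan-2-yl)-2-benzofuran-1(3H)-one (mixture of diastereomers) | CC(C)C1OC(=O)c2c(C(=O)C(O)c3cc(C)c4cc(C(C)C)ccc(C)c3-4)c(C)ccc12
F6 | step 1 | methyl 2-bromo-3-methyl-6-(4,4,5,5-tetramethyl-1,3,2-dioxaborolan-2-yl)benzoate | COC(=O)c1c(B2OC(C)(C)C(C)(C)O2)ccc(C)c1Br
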